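**Strategy.** The quinone ring is disconnected at the bond between carbonyl carbon C1 (the one flanked by the hydroxylated C2) and C6, the only ring CH. Ring carbons C1–C4 (C=O, C–OH, C–hexadecyl, C=O) then map onto the four carbons of a squaric ester and C5–C6 onto a 1-ethoxyvinyl group. The precursor is a 4-(1-ethoxyvinyl)-3-hexadecyl-2-isopropoxy-4-methoxycyclobutenone: heating opens it to a dienylketene whose ketene carbon closes onto the vinyl CH2 terminus in a 6π electrocyclisation, and oxidation in the same flask delivers the quinone with all four oxygens and the side chain in place. The step exploits the 1,2,4,5-tetraoxygenated six-membered ring with its single unsubstituted carbon.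

Key step: step 3

Remark on the chemistry: the target is achiral, so the quaternary cyclobutene centres that appear on the way are carried as racemates (or diastereomer mixtures) and vanish in step 3. Target numbering used below: C1 carbonyl (between C2 and C6), C2–OH, C3–hexadecyl, C4 carbonyl, C5–OH, C6–H. Diisopropyl squarate, ethyl vinyl ether and 1-iodohexadecane are taken as commercial.

**Step 1**
Reactants: 1 diisopropyl squarate; 2 ethyl vinyl ether
Product: 5 4-(1-ethoxyvinyl)-2,3-diisopropoxy-4-methoxycyclobut-2-en-1-one (racemic), via 1-ethoxyvinyllithium 3 (not isolated), via lithium alkoxide adduct 4 (not isolated)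
Conditions: 2, t-BuLi, THF, −78 to 0 °C; then 1, THF, −78 °C; then MeOTf, −78 to 0 °C
Reagents that add atoms: methyl trifluoromethanesulfonate, COS(=O)(=O)C(F)(F)F
Why: tert-Butyllithium lithiates ethyl vinyl ether at the α-carbon and the resulting 1-ethoxyvinyllithium adds 1,2 to one of the two equivalent carbonyl groups of the squarate (organolithium mono-addition to a squaric ester), after which methyl triflate O-methylates the tertiary lithium alkoxide in the same flask to a non-migrating ether; the new quaternary centre is racemic and later becomes a trigonal quinone carbon.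

**Step 2**
Reactants: 5 4-(1-ethoxyvinyl)-2,3-diisopropoxy-4-methoxycyclobut-2-en-1-one; 6 1-iodohexadecane
Product: 10 4-(1-ethoxyvinyl)-3-hexadecyl-2-isopropoxy-4-methoxycyclobut-2-en-1-one (racemic), via hexadecyllithium 7 (not isolated), via lithium carbinolate 8 (not isolated), via tertiary trifluoroacetate 9 (not isolated)
Conditions: 6, t-BuLi (2 equiv), Et2O–pentane, −78 °C to rt; then 5, THF, −78 °C; then (CF3CO)2O, −78 °C; then aq NaHCO3
Reagents that add atoms: water, O
Why: Iodine–lithium exchange gives hexadecyllithium, which adds 1,2 to the only carbonyl of 5 (a vinylogous ester), and trifluoroacetylation of the alkoxide lets the tertiary ester ionise to an isopropoxy-stabilised cyclobutenyl cation that water converts on work-up into the transposed enone (Stork–Danheiser-type 1,3-carbonyl transposition, as used on squarate adducts); the methyl ether at the quaternary carbon cannot ionise, so hexadecyl ends up next to that carbon.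

**Step 3**
Reactants: 10 4-(1-ethoxyvinyl)-3-hexadecyl-2-isopropoxy-4-methoxycyclobut-2-en-1-one
Product: 14 5-ethoxy-3-hexadecyl-2-isopropoxy-1,4-benzoquinone, via dienylketene 11 (not isolated), via cyclohexadienone 12 (not isolated), via methoxyphenol 13 (not isolated)
Conditions: p-xylene (dilute), 138 °C, Ar; then (NH4)2Ce(NO3)6, MeCN–H2O, 0 °C
Reagents that add atoms: water, O
Why: Heating breaks the carbonyl–quaternary carbon bond of cyclobutenone 10 in a conrotatory 4π electrocyclic opening to dienylketene 11, whose ketene carbon (future C1) and enol-ether CH2 terminus (future C6) join in a thermal 6π electrocyclisation to dienone 12; enolisation gives phenol 13, and tetravalent cerium oxidises it to quinone 14 with loss of the methyl group as methanol. The closest known reaction type is the thermal ring expansion of squarate-derived 4-alkenyl-4-oxycyclobutenones to hydroquinones, the alkenyl counterpart of the Moore rearrangement. The six-membered carbocycle is closed in a disrotatory 6π mode, helped by the matched polarity of the nucleophilic enol-ether carbon and the electrophilic ketene carbon. No stereocentre is formed and the one in 10 disappears. The step needs the ethoxyvinyl group to rotate inward so that it lies cis to the ketene, which the methoxy donor on the same carbon secures by its preference for outward rotation; the positions of hexadecyl and the alkoxy groups are already fixed by the order of steps 1 and 2. High dilution keeps the ketene from dimerising before it cyclises.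

**Step 4**
Reactants: 14 5-ethoxy-3-hexadecyl-2-isopropoxy-1,4-benzoquinone
Product: 16 3-hexadecyl-2,5-dihydroxy-1,4-benzoquinone, via disodium quinone dienolate 15 (not isolated)
Conditions: NaOH (2 M aq), EtOH, 80 °C; then HCl (1 M aq)
Reagents that add atoms: sodium hydroxide, [Na+].[OH-]
Why: Both alkoxy groups are vinylogous esters of the quinone carbonyls, so hydroxide replaces them by addition–elimination, and the resulting dianion, a doubly vinylogous carboxylate, is stable to base and gives the target on acidification.

**Compound list**
1 | diisopropyl squarate (3,4-diisopropoxycyclobut-3-ene-1,2-dione) | CC(C)OC1=C(OC(C)C)C(=O)C1=O | starting material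
2 | ethyl vinyl ether | C=COCC | starting material
3 | 1-ethoxyvinyllithium | [Li]C(=C)OCC | intermediate
4 | lithium 1-(1-ethoxyvinyl)-2,3-diisopropoxy-4-oxocyclobut-2-en-1-olate (racemic) | CCOC(=C)C1(O[Li])C(OC(C)C)=C(OC(C)C)C1=O | intermediate
5 | 4-(1-ethoxyvinyl)-2,3-diisopropoxy-4-methoxycyclobut-2-en-1-one (racemic) | CCOC(=C)C1(OC)C(OC(C)C)=C(OC(C)C)C1=O | intermediate
6 | 1-iodohexadecane | CCCCCCCCCCCCCCCCI | starting material
7 | hexadecyllithium | [Li]CCCCCCCCCCCCCCCC | intermediate
8 | lithium 4-(1-ethoxyvinyl)-1-hexadecyl-2,3-diisopropoxy-4-methoxycyclobut-2-en-1-olate (diastereomer mixture) | CCCCCCCCCCCCCCCCC1(O[Li])C(OC(C)C)=C(OC(C)C)C1(OC)C(=C)OCC | intermediate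
9 | 4-(1-ethoxyvinyl)-1-hexadecyl-2,3-diisopropoxy-4-methoxycyclobut-2-en-1-yl trifluoroacetate (diastereomer mixture) | CCCCCCCCCCCCCCCCC1(OC(=O)C(F)(F)F)C(OC(C)C)=C(OC(C)C)C1(OC)C(=C)OCC | intermediate
10 | 4-(1-ethoxyvinyl)-3-hexadecyl-2-isopropoxy-4-methoxycyclobut-2-en-1-one (racemic) | CCCCCCCCCCCCCCCCC1=C(OC(C)C)C(=O)C1(OC)C(=C)OCC | intermediate
11 | (3E)-5-ethoxy-3-hexadecyl-2-isopropoxy-4-methoxyhexa-1,3,5-trien-1-one (ketene and ethoxyvinyl groups cis) | CCCCCCCCCCCCCCCC/C(C(OC(C)C)=C=O)=C(\OC)C(=C)OCC | intermediate
12 | 5-ethoxy-3-hexadecyl-2-isopropoxy-4-methoxycyclohexa-2,4-dien-1-one | CCCCCCCCCCCCCCCCC1=C(OC(C)C)C(=O)CC(OCC)=C1OC | intermediate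
13 | 5-ethoxy-3-hexadecyl-2-isopropoxy-4-methoxyphenol | CCCCCCCCCCCCCCCCc1c(OC(C)C)c(O)cc(OCC)c1OC | intermediate
14 | 5-ethoxy-3-hexadecyl-2-isopropoxy-1,4-benzoquinone | CCCCCCCCCCCCCCCCC1=C(OC(C)C)C(=O)C=C(OCC)C1=O | intermediate
15 | disodium 3-hexadecyl-2,5-dioxido-1,4-benzoquinone | CCCCCCCCCCCCCCCCC1=C([O-])C(=O)C=C([O-])C1=O.[Na+].[Na+] | intermediate
16 | 3-hexadecyl-2,5-dihydroxy-1,4-benzoquinone | CCCCCCCCCCCCCCCCC1=C(O)C(=O)C=C(O)C1=O | target

**Total step count:** 4
**Longest linear sequence:** 4 steps (1 → 5 → 10 → 14 → 16)

**Steps most likely to fail**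

Step 2. The anhydride, or acid formed from it, may attack the acid-labile 1-ethoxyvinyl group while the tertiary alkoxide is being ionised, so that the enol ether is acylated or hydrolysed before the transposition is complete. The fallback separates the addition from the ionisation and triggers the transposition by sulfonylation under amine buffer. It sets out from 5: hexadecyllithium 7 is added as before, but the mixture is quenched at −78 °C with aqueous NH4Cl and the neutral carbinol 4-(1-ethoxyvinyl)-1-hexadecyl-2,3-diisopropoxy-4-methoxycyclobut-2-en-1-ol F1 is isolated. Methanesulfonyl chloride and excess Et3N in CH2Cl2 at −40 °C then give the tertiary methanesulfonate 4-(1-ethoxyvinyl)-1-hexadecyl-2,3-diisopropoxy-4-methoxycyclobut-2-en-1-yl methanesulfonate F2. This ionises in the basic medium and on aqueous NaHCO3 work-up gives the transposed enone, so the fallback comes back to the route at 10.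

Step 3. The ring expansion itself is expected to be dependable; the weak part is the oxidative finish, where tetravalent cerium may dealkylate at the ortho isopropoxy group (ortho-quinone formation) or its acidity may degrade the electron-rich phenol. The fallback keeps the thermal ring closure but replaces the direct oxidative demethylation by a para-selective dearomatisation to a quinone monoketal. It sets out from 10: the thermolysis in p-xylene is stopped after the thermal stage and phenol 13 is isolated under argon. PhI(OAc)2 in MeOH at 0 °C then gives 5-ethoxy-3-hexadecyl-2-isopropoxy-4,4-dimethoxycyclohexa-2,5-dien-1-one F3, and mild hydrolysis with aqueous oxalic acid in THF unmasks the second carbonyl. The fallback comes back to the route at 14.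

Step 4. Addition–elimination may be slow at the isopropoxy-bearing C2, which is shielded by the neighbouring hexadecyl chain, and prolonged heating in base may degrade the quinone. The fallback cleaves the ethers at the arene oxidation level and lets air restore the quinone. It sets out from 14: Na2S2O4 in EtOAc–H2O reduces it to 5-ethoxy-3-hexadecyl-2-isopropoxybenzene-1,4-diol F4. BBr3 in CH2Cl2 (−78 °C to rt) cleaves both alkyl aryl ethers to 3-hexadecylbenzene-1,2,4,5-tetrol F5. Stirring F5 in EtOAc over aqueous NaHCO3 under air oxidises it to the 2,5-dihydroxyquinone, and the fallback comes back to the route at 16.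

**Further compounds**
F1 | step 2 | 4-(1-ethoxyvinyl)-1-hexadecyl-2,3-diisopropoxy-4-methoxycyclobut-2-en-1-ol (diastereomer mixture) | CCCCCCCCCCCCCCCCC1(O)C(OC(C)C)=C(OC(C)C)C1(OC)C(=C)OCC
F2 | step 2 | 4-(1-ethoxyvinyl)-1-hexadecyl-2,3-diisopropoxy-4-methoxycyclobut-2-en-1-yl methanesulfonate (diastereomer mixture) | CCCCCCCCCCCCCCCCC1(OS(C)(=O)=O)C(OC(C)C)=C(OC(C)C)C1(OC)C(=C)OCC
F3 | step 3 | 5-ethoxy-3-hexadecyl-2-isopropoxy-4,4-dimethoxycyclohexa-2,5-dien-1-one | CCCCCCCCCCCCCCCCC1=C(OC(C)C)C(=O)C=C(OCC)C1(OC)OC
F4 | step 4 | 5-ethoxy-3-hexadecyl-2-isopropoxybenzene-1,4-diol | CCCCCCCCCCCCCCCCc1c(OC(C)C)c(O)cc(OCC)c1O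
F5 | step 4 | 3-hexadecylbenzene-1,2,4,5-tetrol | CCCCCCCCCCCCCCCCc1c(O)c(O)cc(O)c1O
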